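**Retrosynthetic overview**
- The target is reached from its 7,7''-dibenzyl ether by hydrogenolysis, which is the only protecting-group step.
- The dibenzyl ether is cut into two molecules of one 2'-hydroxychalcone. Both O1–C2 bonds and the C3–C3'' bond are made in one pot: asymmetric oxa-Michael closure, then oxidative homocoupling of the derived enolates.
- The chalcone comes from a 4'-O-benzyl acetophenone and 4-methoxybenzaldehyde by Claisen–Schmidt condensation.
- Ring order: all four benzene rings are bought; the two pyranone rings (ring C of each flavanone half) form together in the key step; no ring is formed afterwards.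

Assumption: 2',4'-dihydroxy-6'-methoxyacetophenone is taken as a bought catalogue compound.
Assumption: the thiourea pseudoenantiomer used is the one that gives the (2S) series; the sense is read from the CD spectrum of an aliquot of the intermediate flavanone.

**Step 1**
Reactants: 1 2',4'-dihydroxy-6'-methoxyacetophenone
Product: 2 4'-(benzyloxy)-2'-hydroxy-6'-methoxyacetophenone
Conditions: BnBr (1.05 equiv), K2CO3 (1.1 equiv), acetone, reflux, 6 h
Reagents that add atoms: benzyl bromide, BrCc1ccccc1
Why: Williamson ether synthesis; the 4'-OH (para to the acyl group, not hydrogen-bonded) is more acidic and more nucleophilic than the chelated 2'-OH, so mono-benzylation occurs there; no stereocentre.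

**Step 2**
Reactants: 2 4'-(benzyloxy)-2'-hydroxy-6'-methoxyacetophenone; 3 4-methoxybenzaldehyde
Product: 4 (E)-1-[4-(benzyloxy)-2-hydroxy-6-methoxyphenyl]-3-(4-methoxyphenyl)prop-2-en-1-one
Conditions: KOH (50% aq, 10 equiv), EtOH, 0 °C → rt, 36 h; then 1 M HCl, 0 °C; recrystallisation (EtOH)
Reagents that add atoms: none
Why: Claisen–Schmidt (crossed aldol) condensation: the enolate of 2 adds to the non-enolisable aldehyde 3 and E1cB loss of water gives the conjugated E-enone, which rests as the open-chain phenoxide in strong base and is released by cold acidification; recrystallisation removes any racemic flavanone; no stereocentre.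

**Step 3**
Reactants: 4 (E)-1-[4-(benzyloxy)-2-hydroxy-6-methoxyphenyl]-3-(4-methoxyphenyl)prop-2-en-1-one (two molecules)
Product: 7 7,7''-di-O-benzyl-4',4''',5,5''-tetra-O-methylchamaejasmin [(2S,3R,2''S,3''R)-3,3''-biflavanone], via (2S)-flavanone 5 (not isolated), via lithium enolate 6 (not isolated)
Conditions: N-[3,5-bis(trifluoromethyl)phenyl]thiourea of 9-amino-9-deoxy-epi-quinine or 9-amino-9-deoxy-epi-quinidine (10 mol%, whichever pseudoenantiomer leads to the 2S series), toluene, −20 → 0 °C, 48 h; then THF, LiN(i-Pr)2 (1.25 equiv), −78 °C, 20 min; then CuCl2 (1.25 equiv), DMF, −78 °C, 1 h; aq NH4Cl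
Reagents that add atoms: none
Why: Proposed new method: the bifunctional thiourea (quinuclidine as general base for the 2'-OH, thiourea hydrogen-bonded to the enone carbonyl) closes each pyranone ring by a 6-endo oxa-Michael addition on one enone face and so sets C2 as S (closest known type: cinchona-thiourea-catalysed intramolecular oxa-Michael cyclisation of 2'-hydroxychalcone-type enones to flavanones; the 6'-methoxy group twists the enone and favours closure); LiN(i-Pr)2 at −78 °C then gives enolate 6, which divalent copper oxidises by one electron at C3 (closest known type: CuCl2-mediated oxidative homocoupling of ketone lithium enolates to 1,4-diketones), and two units join at C3 anti to the 2-aryl group, so both new centres are R (2,3-trans, also the thermodynamic arrangement at these epimerisable positions); two units of the same handedness can give only the twofold-symmetric (2S,3R,2''S,3''R) dimer while the minor enantiomer is drained into the separable meso-type dimer, so 7 is enantiomerically purer than 5 (Horeau-type amplification; 90% ee in 5 corresponds statistically to about 99% ee in 7).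

**Step 4**
Reactants: 7 7,7''-di-O-benzyl-4',4''',5,5''-tetra-O-methylchamaejasmin
Product: 8 4',4''',5,5''-tetramethylchamaejasmin
Conditions: H2 (1 atm), Pd/C (10 wt% Pd, 10 mol% Pd), EtOAc–THF (1:1), rt, 1–3 h (TLC control)
Reagents that add atoms: none
Why: hydrogenolysis of aryl benzyl ethers over palladium on carbon is much faster than cleavage of the cyclic benzylic C2–O1 ether or reduction of the aryl ketones, and the neutral medium leaves all four stereocentres untouched.

**Compound list**
1 | 2',4'-dihydroxy-6'-methoxyacetophenone | CC(=O)c1c(O)cc(O)cc1OC | starting material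
2 | 4'-(benzyloxy)-2'-hydroxy-6'-methoxyacetophenone | CC(=O)c1c(O)cc(OCc2ccccc2)cc1OC | intermediate
3 | 4-methoxybenzaldehyde | COc1ccc(C=O)cc1 | starting material
4 | (E)-1-[4-(benzyloxy)-2-hydroxy-6-methoxyphenyl]-3-(4-methoxyphenyl)prop-2-en-1-one | COc1ccc(/C=C/C(=O)c2c(O)cc(OCc3ccccc3)cc2OC)cc1 | intermediate
5 | (2S)-7-(benzyloxy)-5-methoxy-2-(4-methoxyphenyl)chroman-4-one | COc1ccc([C@H]2Oc3cc(OCc4ccccc4)cc(OC)c3C(=O)C2)cc1 | intermediate
6 | lithium (2S)-7-(benzyloxy)-5-methoxy-2-(4-methoxyphenyl)-2H-chromen-4-olate | COc1ccc([C@H]2Oc3cc(OCc4ccccc4)cc(OC)c3C([O-])=C2)cc1.[Li+] | intermediate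
7 | (2S,3R,2''S,3''R)-7,7''-bis(benzyloxy)-5,5''-dimethoxy-2,2''-bis(4-methoxyphenyl)-[3,3''-bichromane]-4,4''-dione (7,7''-di-O-benzyl-4',4''',5,5''-tetra-O-methylchamaejasmin) | COc1ccc([C@H]2Oc3cc(OCc4ccccc4)cc(OC)c3C(=O)[C@@H]2[C@H]2C(=O)c3c(OC)cc(OCc4ccccc4)cc3O[C@@H]2c2ccc(OC)cc2)cc1 | intermediate
8 | (2S,3R,2''S,3''R)-7,7''-dihydroxy-5,5''-dimethoxy-2,2''-bis(4-methoxyphenyl)-[3,3''-bichromane]-4,4''-dione (4',4''',5,5''-tetramethylchamaejasmin) | COc1ccc([C@H]2Oc3cc(O)cc(OC)c3C(=O)[C@@H]2[C@H]2C(=O)c3c(OC)cc(O)cc3O[C@@H]2c2ccc(OC)cc2)cc1 | target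

**Totals**
Total step count: 4. Longest linear sequence: 4 (1 → 2 → 4 → 7 → 8).

**Steps most likely to fail**

1. Step 3 (one-pot ring closure and coupling). The risks are modest enantioselectivity in the oxa-Michael closure, E1cB ring-opening of enolate 6 back to the chalcone phenoxide (which costs yield and returns recyclable 4, but does not scramble what couples), and α-chlorination or fragmentation instead of C3–C3'' coupling. The fallback sets out from 2 and comes back at 7, and makes the C3–C3'' bond before the rings exist. Acetophenone 2 is treated with LiN(i-Pr)2 (2.2 equiv, THF, −78 °C) to give the dilithium phenoxide–enolate of 2 F1. CuCl2 in DMF oxidises this primary enolate, which has no β-aryloxy leaving group and no stereocentre, to 1,4-bis[4-(benzyloxy)-2-hydroxy-6-methoxyphenyl]butane-1,4-dione F2. Twofold Claisen–Schmidt condensation of F2 with aldehyde 3 (KOH, EtOH) gives the bis-chalcone (2E,3E)-1,4-bis[4-(benzyloxy)-2-hydroxy-6-methoxyphenyl]-2,3-bis[(4-methoxyphenyl)methylidene]butane-1,4-dione F3; the alkene geometry is lost on cyclisation and does not matter. The thiourea (pseudoenantiomer chosen for the configuration of 7; toluene, 0 °C) then closes both pyranone rings of one molecule by a double oxa-Michael addition. This passes through the mono-cyclised (2S,3R)-7-(benzyloxy)-3-{(E)-1-[4-(benzyloxy)-2-hydroxy-6-methoxybenzoyl]-2-(4-methoxyphenyl)ethenyl}-5-methoxy-2-(4-methoxyphenyl)chroman-4-one F4. The catalyst sets C2 and C2'', and C3 and C3'' settle trans by protonation and equilibration, to give 7.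

2. Step 4 (hydrogenolysis). The risk is competing cleavage of the benzylic C2–O1 bond (giving a dihydrochalcone) or ketone reduction. The fallback sets out from 1 and comes back at 8, carrying the 7-oxygen as an acid-labile acetal instead. Compound 1 with chloromethyl methyl ether and K2CO3 in acetone gives 2'-hydroxy-6'-methoxy-4'-(methoxymethoxy)acetophenone F5. Condensation with 3 as in step 2 gives (E)-1-[2-hydroxy-6-methoxy-4-(methoxymethoxy)phenyl]-3-(4-methoxyphenyl)prop-2-en-1-one F6. The one-pot sequence of step 3 then runs through (2S)-5-methoxy-7-(methoxymethoxy)-2-(4-methoxyphenyl)chroman-4-one F7 and lithium (2S)-5-methoxy-7-(methoxymethoxy)-2-(4-methoxyphenyl)-2H-chromen-4-olate F8 to 7,7''-bis-O-(methoxymethyl)-4',4''',5,5''-tetra-O-methylchamaejasmin F9. HCl (1.25 M in MeOH)–THF at 40 °C then frees both phenols to give 8; C3 stays trans under acid and C2 is not touched.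

3. Step 2 (Claisen–Schmidt condensation). The risk is a sluggish reaction of the deactivated 2'-phenoxide and contamination of 4 with racemic flavanone, which would lower the enantiomeric purity entering step 3. The fallback sets out from 2 and comes back at 4, masking the nucleophilic phenol during the condensation. Compound 2 with chloromethyl methyl ether and i-Pr2NEt in CH2Cl2 at 40 °C gives 4'-(benzyloxy)-6'-methoxy-2'-(methoxymethoxy)acetophenone F10. Condensation with 3 (KOH, EtOH, rt), now through a neutral ketone enolate and with no possibility of ring closure, gives (E)-1-[4-(benzyloxy)-2-methoxy-6-(methoxymethoxy)phenyl]-3-(4-methoxyphenyl)prop-2-en-1-one F11. Brief treatment with HCl (1.25 M in MeOH)–THF at rt removes the acetal and returns 4.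

**Further compounds**
F1 | step 3 | dilithium phenoxide–enolate of 2 | [Li+].[Li+].[O-]C(=C)c1c([O-])cc(OCc2ccccc2)cc1OC
F2 | step 3 | 1,4-bis[4-(benzyloxy)-2-hydroxy-6-methoxyphenyl]butane-1,4-dione | O=C(CCC(=O)c1c(O)cc(OCc2ccccc2)cc1OC)c1c(O)cc(OCc2ccccc2)cc1OC
F3 | step 3 | (2E,3E)-1,4-bis[4-(benzyloxy)-2-hydroxy-6-methoxyphenyl]-2,3-bis[(4-methoxyphenyl)methylidene]butane-1,4-dione | COc1ccc(/C=C(/C(=O)c2c(O)cc(OCc3ccccc3)cc2OC)C(=C/c2ccc(OC)cc2)\C(=O)c2c(O)cc(OCc3ccccc3)cc2OC)cc1
F4 | step 3 | (2S,3R)-7-(benzyloxy)-3-{(E)-1-[4-(benzyloxy)-2-hydroxy-6-methoxybenzoyl]-2-(4-methoxyphenyl)ethenyl}-5-methoxy-2-(4-methoxyphenyl)chroman-4-one | COc1ccc([C@H]2Oc3cc(OCc4ccccc4)cc(OC)c3C(=O)[C@@H]2C(=C/c2ccc(OC)cc2)\C(=O)c2c(O)cc(OCc3ccccc3)cc2OC)cc1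
F5 | step 4 | 2'-hydroxy-6'-methoxy-4'-(methoxymethoxy)acetophenone | CC(=O)c1c(O)cc(OCOC)cc1OC
F6 | step 4 | (E)-1-[2-hydroxy-6-methoxy-4-(methoxymethoxy)phenyl]-3-(4-methoxyphenyl)prop-2-en-1-one | COCOc1cc(O)c(C(=O)/C=C/c2ccc(OC)cc2)c(OC)c1
F7 | step 4 | (2S)-5-methoxy-7-(methoxymethoxy)-2-(4-methoxyphenyl)chroman-4-one | COCOc1cc(OC)c2C(=O)C[C@@H](c3ccc(OC)cc3)Oc2c1
F8 | step 4 | lithium (2S)-5-methoxy-7-(methoxymethoxy)-2-(4-methoxyphenyl)-2H-chromen-4-olate | COCOc1cc(OC)c2C([O-])=C[C@@H](c3ccc(OC)cc3)Oc2c1.[Li+]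
F9 | step 4 | 7,7''-bis-O-(methoxymethyl)-4',4''',5,5''-tetra-O-methylchamaejasmin | COc1ccc([C@H]2Oc3cc(OCOC)cc(OC)c3C(=O)[C@@H]2[C@H]2C(=O)c3c(OC)cc(OCOC)cc3O[C@@H]2c2ccc(OC)cc2)cc1
F10 | step 2 | 4'-(benzyloxy)-6'-methoxy-2'-(methoxymethoxy)acetophenone | CC(=O)c1c(OCOC)cc(OCc2ccccc2)cc1OC
F11 | step 2 | (E)-1-[4-(benzyloxy)-2-methoxy-6-(methoxymethoxy)phenyl]-3-(4-methoxyphenyl)prop-2-en-1-one | COCOc1cc(OCc2ccccc2)cc(OC)c1C(=O)/C=C/c1ccc(OC)cc1
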